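All runs are simulated on assumed constants.

On the readings, Z needs 11.3 d to halve between 5.00 d and 12.0 d of Friday's run, and 10.3 d between 4.00 d and 12.0 d of Tuesday's. I take their mean, 10.8 d, as the late fade half-life, the time in which Z halves in the later part of a run, an apparent first-order half-life.

common to all: X 13 mM

| run | E | remark | time |
|---|---|---|---|
| Tuesday's | 7.7 mM | run made earlier |  |
| Friday's | 33 mM | run made earlier |  |
| oak | 8.00 mM |  | 12 d |
| larch | 15.0 mM |  | 12 d |
| maple | 30.0 mM |  | 12 d |

| Tuesday's: time / d | Tuesday's: Z / % | Friday's: time / d | Friday's: Z / % |
|---|---|---|---|
| 1.67 | 18 | 1.04 | 49 |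
| 4.00 | 12 | 2.00 | 38 |
| 8.00 | 11 | 5.00 | 20 |
| 12.0 | 7 | 12.0 | 13 |

(scatter of a reading: 1.5 percentage points)

- the analysis behind the earlier runs scatters by 1.5 percentage points, standard deviation
- "hardly changes" means that all values lie within two and a half points (for a concentration: within two and a half percent of the largest)

- amount of Z at the end, in percent of the X charged for oak, larch, maple, in this order
- how the row runs (falls all the way / rises all the way / rises, then falls / hardly changes / falls, then rises)

A single end reading carries the whole scatter, so I bring a second reading forward to the end of each run and average the two. Tuesday's reading at 8.00 d, carried over the late fade half-life, joins the end reading to give 7.75%. Friday's reading at 5.00 d, treated likewise, gives 12.9%. Drawn straight against the logarithm of the E charged, these put maple at 12.5%.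

The weak link is the one half-life for both charges. Earlier on, the readings have Friday's Z halving in 3.24 d, faster than Tuesday's 3.98 d. Scaling the late value by that ratio gives Friday's run 8.76 d, and its end becomes 12.2%. For oak, larch and maple I commit to 7.87%, 9.81% and 12.0%, a rise of 4.1 percentage points.

The forecast says 7.5%, 10% and 13%, shape: rises all the way, on the ground “Interpolating, with a saturating curve and a power law agreeing”. It shares my shape and stands higher than my reckoning at maple.

The simulation gives 7.92%, 9.25% and 10.2%, shape: hardly changes.

    X + E ⇌ Z + Q (K = 2.10, k = 6.71 /M/h)
    X ⇌ J (K = 1.20, k = 0.00466 /h)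
    E → D (k = 0.125 /h)

In oak at the end, the step X + E ⇌ Z + Q taken by itself, both ways together, relaxes with a half-life of 0.600 d, shorter than the 12 d of the run, and 0.26% of oak's E charge is left. Over the second stretch of the run, from 6.00 d to 12.0 d, the late fade half-life is 9.80 d in oak and 7.12 d in maple, shorter than in oak, beside the 10.8 d carried from the earlier runs. Maple's lead over oak in Z goes from 6.2 points at 6.00 d to 2.3 points at 12.0 d.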